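**Assumption:** the SMILES is taken literally, i.e. (1S,4aS,6S,8aR) in decalin numbering: trans-decalin, with the C6–OH and the C1–CH2OAr both axial on the face opposite the angular methyl.

## Retrosynthetic overview

1. Target ⇐ enol triflate 21 (vinylic CH3 by Negishi coupling, TES removal) ⇐ ketone 20 (kinetic enol triflate).
2. 20 ⇐ trans-hydrindanone 9 + aryl chloromethyl ether 17. A one-carbon ring enlargement (1,2-shift of the quaternary carbon onto a lithium bromocarbenoid) gives the ring-B enolate, which is alkylated anti to the angular methyl.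
3. 9 ⇐ Hajos–Parrish-type enedione 4 (ketal; Birch reductive methylation for the trans fusion and gem-dimethyl; L-Selectride for the axial OH) ⇐ 2-methylcyclopentane-1,3-dione + ethyl vinyl ketone.
4. 17 ⇐ esculetin 14 (7-O-CH2SMe, 6-O-Me, SO2Cl2) ⇐ 1,4-benzoquinone (Thiele–Winter) + ethyl propiolate.
5. Ring order: ring A is annulated onto the cyclopentanedione; the pyranone is built onto the arene; ring B (cyclopentanone → cyclohexanone) is formed last, at the fragment union.

## Route

Step 1
Reactants: 1 2-methylcyclopentane-1,3-dione; 2 pent-1-en-3-one (ethyl vinyl ketone)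
Product: 4 (7aR)-4,7a-dimethyl-2,3,7,7a-tetrahydro-1H-indene-1,5(6H)-dione, via triketone 3 (not isolated)
Conditions: H2O, rt; evaporate; D-phenylalanine (1 equiv, recovered), 1 M HClO4 (0.4 equiv), MeCN, reflux
Reagents that add atoms: none
Why: Michael addition, then amino-acid-mediated Hajos–Parrish (Eder–Sauer–Wiechert) aldol condensation; D-phenylalanine gives the (7aR) quaternary centre (mirror image of the L-Phe series), and ee is raised by recrystallisation.

Step 2
Reactants: 4 (7aR)-4,7a-dimethyl-2,3,7,7a-tetrahydro-1H-indene-1,5(6H)-dione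
Product: 5 (7a'R)-4',7a'-dimethyl-2',3',7',7a'-tetrahydrospiro[1,3-dioxolane-2,1'-inden]-5'(6'H)-one
Conditions: HOCH2CH2OH (1.5 equiv), p-TsOH·H2O (5 mol %), 4 Å MS, CH2Cl2, rt
Reagents that add atoms: ethane-1,2-diol (OCCO)
Why: Chemoselective acetalisation; the saturated cyclopentanone is more electrophilic than the conjugated α-methyl enone carbonyl.

Step 3
Reactants: 5 (7a'R)-4',7a'-dimethyl-2',3',7',7a'-tetrahydrospiro[1,3-dioxolane-2,1'-inden]-5'(6'H)-one
Product: 6 (3a'R,7a'R)-4',4',7a'-trimethylhexahydrospiro[1,3-dioxolane-2,1'-inden]-5'(4'H)-one (trans-fused)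
Conditions: Li (2.2 equiv), H2O (1.0 equiv), NH3(l)/THF, −78 → −33 °C; then MeI (5 equiv), −78 °C → rt
Reagents that add atoms: iodomethane (CI)
Why: Stork reductive alkylation (Birch-type enone reduction); protonation of the β-carbon anti to the angular methyl sets the trans ring fusion, and the regiodefined lithium enolate is C-methylated to the gem-dimethyl ketone.

Step 4
Reactants: 6 (3a'R,7a'R)-4',4',7a'-trimethylhexahydrospiro[1,3-dioxolane-2,1'-inden]-5'(4'H)-one
Product: 8 (3aR,5S,7aR)-5-hydroxy-4,4,7a-trimethyloctahydro-1H-inden-1-one, via hydroxy ketal 7 (not isolated)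
Conditions: L-Selectride (1.3 equiv), THF, −78 °C; then 2 M aq HCl, THF, rt
Reagents that add atoms: water (O)
Why: The bulky hydride attacks the 4,4-dimethyl ketone along the equatorial trajectory, giving the axial (5S) alcohol (syn to H-3a, anti to the angular methyl); aqueous acid then hydrolyses the dioxolane.

Step 5
Reactants: 8 (3aR,5S,7aR)-5-hydroxy-4,4,7a-trimethyloctahydro-1H-inden-1-one
Product: 9 (3aR,5S,7aR)-4,4,7a-trimethyl-5-[(triethylsilyl)oxy]octahydro-1H-inden-1-one
Conditions: TESCl (1.5 equiv), imidazole (3 equiv), DMAP (cat.), DMF, rt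
Reagents that add atoms: chlorotriethylsilane (CC[Si](Cl)(CC)CC)
Why: Standard silylation masks the only OH before the organolithium chemistry; the TES group is removed by dilute acid in the last step.

Step 6
Reactants: 10 1,4-benzoquinone
Product: 11 benzene-1,2,4-triyl triacetate
Conditions: Ac2O, conc. H2SO4 (cat.), 40–50 °C
Reagents that add atoms: acetic anhydride (CC(=O)OC(C)=O)
Why: Thiele–Winter acetoxylation: acid-catalysed conjugate addition of acetate to the quinone, aromatisation and acetylation.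

Step 7
Reactants: 11 benzene-1,2,4-triyl triacetate; 12 ethyl prop-2-ynoate (ethyl propiolate)
Product: 14 6,7-dihydroxy-2H-chromen-2-one (esculetin), via benzene-1,2,4-triol 13 (not isolated)
Conditions: HCl (cat.), MeOH, reflux, N2; evaporate; then 12, ZnCl2 (1 equiv), 1,4-dioxane, 100 °C
Reagents that add atoms: none
Why: Methanolysis frees the air-sensitive triol, which undergoes a ZnCl2-promoted Pechmann-type hydroarylation/lactonisation with the propiolate at the ring carbon para to one OH and ortho to another.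

Step 8
Reactants: 14 6,7-dihydroxy-2H-chromen-2-one
Product: 15 6-hydroxy-7-[(methylsulfanyl)methoxy]-2H-chromen-2-one
Conditions: NaH (1.0 equiv), DMF, 0 °C; MeSCH2Cl (1.05 equiv), NaI (cat.), 0 °C → rt
Reagents that add atoms: chloromethyl methyl sulfide (CSCCl)
Why: Williamson etherification of the monophenoxide; the 7-OH is conjugated to the lactone carbonyl and is the more acidic one, so one equivalent of base directs alkylation to O7.

Step 9
Reactants: 15 6-hydroxy-7-[(methylsulfanyl)methoxy]-2H-chromen-2-one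
Product: 16 6-methoxy-7-[(methylsulfanyl)methoxy]-2H-chromen-2-one
Conditions: MeI (1.5 equiv), K2CO3, acetone, rt
Reagents that add atoms: iodomethane (CI)
Why: Williamson O-methylation of the remaining phenol; the phenoxide is far more nucleophilic than the thioether.

Step 10
Reactants: 16 6-methoxy-7-[(methylsulfanyl)methoxy]-2H-chromen-2-one
Product: 17 7-(chloromethoxy)-6-methoxy-2H-chromen-2-one
Conditions: SO2Cl2 (1.05 equiv), CH2Cl2, −20 → 0 °C, 20 min; volatiles removed in vacuo, used crude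
Reagents that add atoms: sulfuryl chloride (O=S(=O)(Cl)Cl)
Why: Chlorinolysis of the O,S-acetal via the chlorosulfonium ion, the standard way from a methylthiomethyl ether to an aryl chloromethyl ether.

Step 11
Reactants: 9 (3aR,5S,7aR)-4,4,7a-trimethyl-5-[(triethylsilyl)oxy]octahydro-1H-inden-1-one; 17 7-(chloromethoxy)-6-methoxy-2H-chromen-2-one
Product: 20 6-methoxy-7-{[(1S,4aS,6S,8aR)-5,5,8a-trimethyl-2-oxo-6-[(triethylsilyl)oxy]decahydronaphthalen-1-yl]methoxy}-2H-chromen-2-one, via dibromomethyl carbinolate 18 (not isolated), via ring-enlarged lithium enolate 19 (not isolated)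
Conditions: 9, CH2Br2 (1.3 equiv), THF, −78 °C, LiTMP (1.3 equiv); n-BuLi (1.3 equiv), −95 → −20 °C; recool to −78 °C, 17 (1.5 equiv) in THF, −78 → −40 °C; aq NH4Cl
Reagents that add atoms: dibromomethane (BrCBr)
Why: Proposed new method: one-flask ring enlargement/aryloxymethylation. LiCHBr2 adds to the cyclopentanone anti to the angular methyl; Br/Li exchange gives a β-oxido bromocarbenoid in which the electron-richer quaternary carbon migrates (1,2-shift, loss of LiBr) to give regiospecifically the C1=C2 enolate of the 2-decalone; this enolate is C-alkylated by the SN2-type chloromethyl ether 17 along the axial trajectory anti to the angular methyl, which sets C1 (S) with the side chain axial. The closest known chemistry is the Taguchi–Yamamoto–Nozaki β-oxido carbenoid ring enlargement with trapping of the enolate (MeI, TMSCl) and enolate alkylation with benzyl chloromethyl ether; neither has been shown with an α-quaternary hydrindanone or a heteroaryl chloromethyl ether.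

Step 12
Reactants: 20 6-methoxy-7-{[(1S,4aS,6S,8aR)-5,5,8a-trimethyl-2-oxo-6-[(triethylsilyl)oxy]decahydronaphthalen-1-yl]methoxy}-2H-chromen-2-one
Product: 21 (1S,4aS,6S,8aR)-1-{[(6-methoxy-2-oxo-2H-chromen-7-yl)oxy]methyl}-5,5,8a-trimethyl-6-[(triethylsilyl)oxy]-1,4,4a,5,6,7,8,8a-octahydronaphthalen-2-yl trifluoromethanesulfonate
Conditions: PhNTf2 (1.3 equiv), THF, −78 °C; KHMDS (1.15 equiv) added dropwise (in situ trapping), −78 °C, 1 h
Reagents that add atoms: N-phenylbis(trifluoromethanesulfonimide) (O=S(=O)(N(c1ccccc1)S(=O)(=O)C(F)(F)F)C(F)(F)F)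
Why: Kinetic enol triflate formation; the hindered base removes the axial H of the C3 methylene and not the equatorial, neopentyl C1–H, and in situ trapping prevents equilibration or β-elimination of the aryloxide.

Step 13
Reactants: 21 (1S,4aS,6S,8aR)-1-{[(6-methoxy-2-oxo-2H-chromen-7-yl)oxy]methyl}-5,5,8a-trimethyl-6-[(triethylsilyl)oxy]-1,4,4a,5,6,7,8,8a-octahydronaphthalen-2-yl trifluoromethanesulfonate
Product: 23 7-{[(1S,4aS,6S,8aR)-6-hydroxy-2,5,5,8a-tetramethyl-1,4,4a,5,6,7,8,8a-octahydronaphthalen-1-yl]methoxy}-6-methoxy-2H-chromen-2-one, via silyl ether 22 (not isolated)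
Conditions: MeZnCl (3 equiv), Pd(PPh3)4 (5 mol %), THF, 50 °C; then 1 M aq HCl, THF/MeOH, rt
Reagents that add atoms: methylzinc chloride (C[Zn]Cl)
Why: Negishi cross-coupling of the alkenyl triflate installs the vinylic methyl without moving the double bond or touching a stereocentre (the organozinc tolerates the lactone); dilute acid then cleaves the TES ether.

## Compound list

1 | 2-methylcyclopentane-1,3-dione | CC1C(=O)CCC1=O | starting material
2 | pent-1-en-3-one | C=CC(=O)CC | starting material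
3 | 2-methyl-2-(3-oxopentyl)cyclopentane-1,3-dione | CCC(=O)CCC1(C)C(=O)CCC1=O | intermediate
4 | (7aR)-4,7a-dimethyl-2,3,7,7a-tetrahydro-1H-indene-1,5(6H)-dione | O=C1CCC2=C(C)C(=O)CC[C@@]12C | intermediate
5 | (7a'R)-4',7a'-dimethyl-2',3',7',7a'-tetrahydrospiro[1,3-dioxolane-2,1'-inden]-5'(6'H)-one | O1CCOC12CCC3=C(C)C(=O)CC[C@@]23C | intermediate
6 | (3a'R,7a'R)-4',4',7a'-trimethylhexahydrospiro[1,3-dioxolane-2,1'-inden]-5'(4'H)-one | O1CCOC12CC[C@@H]3C(C)(C)C(=O)CC[C@@]23C | intermediate
7 | (3a'R,5'S,7a'R)-4',4',7a'-trimethyloctahydrospiro[1,3-dioxolane-2,1'-inden]-5'-ol | O1CCOC12CC[C@@H]3C(C)(C)[C@@H](O)CC[C@@]23C | intermediate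
8 | (3aR,5S,7aR)-5-hydroxy-4,4,7a-trimethyloctahydro-1H-inden-1-one | O=C1CC[C@@H]2C(C)(C)[C@@H](O)CC[C@]21C | intermediate
9 | (3aR,5S,7aR)-4,4,7a-trimethyl-5-[(triethylsilyl)oxy]octahydro-1H-inden-1-one | O=C1CC[C@@H]2C(C)(C)[C@@H](O[Si](CC)(CC)CC)CC[C@]21C | intermediate
10 | 1,4-benzoquinone | O=C1C=CC(=O)C=C1 | starting material
11 | benzene-1,2,4-triyl triacetate | CC(=O)Oc1ccc(OC(C)=O)c(OC(C)=O)c1 | intermediate
12 | ethyl prop-2-ynoate | C#CC(=O)OCC | starting material
13 | benzene-1,2,4-triol | Oc1ccc(O)c(O)c1 | intermediate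
14 | 6,7-dihydroxy-2H-chromen-2-one (esculetin) | Oc1cc2ccc(=O)oc2cc1O | intermediate
15 | 6-hydroxy-7-[(methylsulfanyl)methoxy]-2H-chromen-2-one | Oc1cc2ccc(=O)oc2cc1OCSC | intermediate
16 | 6-methoxy-7-[(methylsulfanyl)methoxy]-2H-chromen-2-one | COc1cc2ccc(=O)oc2cc1OCSC | intermediate
17 | 7-(chloromethoxy)-6-methoxy-2H-chromen-2-one | COc1cc2ccc(=O)oc2cc1OCCl | intermediate
18 | lithium (1R,3aR,5S,7aR)-1-(dibromomethyl)-4,4,7a-trimethyl-5-[(triethylsilyl)oxy]octahydro-1H-inden-1-olate | [Li]O[C@]1(C(Br)Br)CC[C@@H]2C(C)(C)[C@@H](O[Si](CC)(CC)CC)CC[C@]21C | intermediate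
19 | lithium (4aS,6S,8aR)-5,5,8a-trimethyl-6-[(triethylsilyl)oxy]-3,4,4a,5,6,7,8,8a-octahydronaphthalen-2-olate | C1=C(O[Li])CC[C@@H]2C(C)(C)[C@@H](O[Si](CC)(CC)CC)CC[C@]21C | intermediate
20 | 6-methoxy-7-{[(1S,4aS,6S,8aR)-5,5,8a-trimethyl-2-oxo-6-[(triethylsilyl)oxy]decahydronaphthalen-1-yl]methoxy}-2H-chromen-2-one | COc1cc2ccc(=O)oc2cc1OC[C@H]1C(=O)CC[C@@H]2C(C)(C)[C@@H](O[Si](CC)(CC)CC)CC[C@]21C | intermediate
21 | (1S,4aS,6S,8aR)-1-{[(6-methoxy-2-oxo-2H-chromen-7-yl)oxy]methyl}-5,5,8a-trimethyl-6-[(triethylsilyl)oxy]-1,4,4a,5,6,7,8,8a-octahydronaphthalen-2-yl trifluoromethanesulfonate | COc1cc2ccc(=O)oc2cc1OC[C@H]1C(OS(=O)(=O)C(F)(F)F)=CC[C@@H]2C(C)(C)[C@@H](O[Si](CC)(CC)CC)CC[C@]21C | intermediate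
22 | 6-methoxy-7-{[(1S,4aS,6S,8aR)-2,5,5,8a-tetramethyl-6-[(triethylsilyl)oxy]-1,4,4a,5,6,7,8,8a-octahydronaphthalen-1-yl]methoxy}-2H-chromen-2-one | COc1cc2ccc(=O)oc2cc1OC[C@H]1C(C)=CC[C@@H]2C(C)(C)[C@@H](O[Si](CC)(CC)CC)CC[C@]21C | intermediate
23 | 7-{[(1S,4aS,6S,8aR)-6-hydroxy-2,5,5,8a-tetramethyl-1,4,4a,5,6,7,8,8a-octahydronaphthalen-1-yl]methoxy}-6-methoxy-2H-chromen-2-one | COc1cc2ccc(=O)oc2cc1OC[C@H]1C(C)=CC[C@@H]2C(C)(C)[C@@H](O)CC[C@]21C | target

## Step count and risks

Total step count: 13. Longest linear sequence: 8 steps (steps 1–5, then 11–13; the coumarin arm, steps 6–10 then 11–13, is equally long).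

**Step 2 (chemoselective mono-ketalisation).** The enone carbonyl may ketalise with double-bond migration, or a bis-ketal may form. The fallback sets out from 4 and comes back at 9. The cyclopentanone is carried as an exocyclic alkene instead of being protected. Chemoselective Wittig methylenation of the saturated ketone (Ph3P=CH2, THF, 0 °C) gives the methylidene enone F1. Li/NH3 followed by MeI gives the trans-fused gem-dimethyl ketone F2. L-Selectride gives the axial alcohol F3, and TESCl/imidazole gives the silyl ether F4. Ozonolysis (O3, CH2Cl2/MeOH, −78 °C; Me2S) then releases ketone 9.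

**Step 11 (the proposed new one-flask ring enlargement/aryloxymethylation).** Possible failures are O- instead of C-alkylation by the new reagent 17, loss of the aryloxide from the product by β-elimination, or decomposition of 17 under the basic conditions. The fallback sets out from 9 and comes back at 22, using only known chemistry. The ring enlargement is run in its established form and enolate 19 is alkylated with benzyl chloromethyl ether, a standard enolate electrophile, to give the benzyloxymethyl ketone F5. KHMDS/PhNTf2 gives the enol triflate F6, and MeZnCl/Pd(PPh3)4 gives the methyl alkene benzyl ether F7. Lithium di-tert-butylbiphenylide (THF, −78 °C) removes the benzyl group to give the primary alcohol F8. Mitsunobu etherification (PPh3, DIAD, THF) with scopoletin F9, obtained from 16 by cleaving the methylthiomethyl group (MeI, NaHCO3, aqueous acetone), gives 22, which is desilylated as in step 13. This fallback does not cover a failure of the carbenoid migration itself.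

**Step 12 (kinetic enol triflate of a β-aryloxy ketone).** Deprotonation at C1 would expel the coumarinyl oxide or erode the C1 configuration. The fallback sets out from 20 and comes back at 22, and avoids any enolate. Non-basic, ketone-selective Takai–Lombardo methylenation (Zn, CH2Br2, TiCl4, THF/CH2Cl2, 0 °C → rt) gives the exocyclic alkene F10. A cobalt-hydride (hydrogen-atom-transfer) alkene isomerisation (Co(salen)Cl cat., PhSiH3 cat., benzene, rt) then moves the 1,1-disubstituted double bond into the ring towards the less hindered CH2, giving 22.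

## Further compounds

F1 | step 2 | (7aS)-4,7a-dimethyl-1-methylidene-1,2,3,6,7,7a-hexahydro-5H-inden-5-one | C=C1CCC2=C(C)C(=O)CC[C@@]12C
F2 | step 2 | (3aS,7aR)-4,4,7a-trimethyl-1-methylideneoctahydro-5H-inden-5-one | C=C1CC[C@@H]2C(C)(C)C(=O)CC[C@@]12C
F3 | step 2 | (3aS,5S,7aR)-4,4,7a-trimethyl-1-methylideneoctahydro-1H-inden-5-ol | C=C1CC[C@@H]2C(C)(C)[C@@H](O)CC[C@@]12C
F4 | step 2 | triethyl{[(3aS,5S,7aR)-4,4,7a-trimethyl-1-methylideneoctahydro-1H-inden-5-yl]oxy}silane | C=C1CC[C@@H]2C(C)(C)[C@@H](O[Si](CC)(CC)CC)CC[C@@]12C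
F5 | step 11 | (1S,4aS,6S,8aR)-1-[(benzyloxy)methyl]-5,5,8a-trimethyl-6-[(triethylsilyl)oxy]octahydronaphthalen-2(1H)-one | c1ccccc1COC[C@H]1C(=O)CC[C@@H]2C(C)(C)[C@@H](O[Si](CC)(CC)CC)CC[C@]21C
F6 | step 11 | (1S,4aS,6S,8aR)-1-[(benzyloxy)methyl]-5,5,8a-trimethyl-6-[(triethylsilyl)oxy]-1,4,4a,5,6,7,8,8a-octahydronaphthalen-2-yl trifluoromethanesulfonate | c1ccccc1COC[C@H]1C(OS(=O)(=O)C(F)(F)F)=CC[C@@H]2C(C)(C)[C@@H](O[Si](CC)(CC)CC)CC[C@]21C
F7 | step 11 | benzyl [(1S,4aS,6S,8aR)-2,5,5,8a-tetramethyl-6-[(triethylsilyl)oxy]-1,4,4a,5,6,7,8,8a-octahydronaphthalen-1-yl]methyl ether | c1ccccc1COC[C@H]1C(C)=CC[C@@H]2C(C)(C)[C@@H](O[Si](CC)(CC)CC)CC[C@]21C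
F8 | step 11 | [(1S,4aS,6S,8aR)-2,5,5,8a-tetramethyl-6-[(triethylsilyl)oxy]-1,4,4a,5,6,7,8,8a-octahydronaphthalen-1-yl]methanol | OC[C@H]1C(C)=CC[C@@H]2C(C)(C)[C@@H](O[Si](CC)(CC)CC)CC[C@]21C
F9 | step 11 | 7-hydroxy-6-methoxy-2H-chromen-2-one (scopoletin) | COc1cc2ccc(=O)oc2cc1O
F10 | step 12 | 6-methoxy-7-{[(1S,4aS,6S,8aR)-5,5,8a-trimethyl-2-methylidene-6-[(triethylsilyl)oxy]decahydronaphthalen-1-yl]methoxy}-2H-chromen-2-one | COc1cc2ccc(=O)oc2cc1OC[C@H]1C(=C)CC[C@@H]2C(C)(C)[C@@H](O[Si](CC)(CC)CC)CC[C@]21C
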